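**Plan**
- Retrosynthetic cuts: the two C4–O sulfate esters (last step); C11=C12 and C11'=C12' (twofold Wittig, C15 + C10 + C15); C7=C8 (Horner–Wadsworth–Emmons with a C5 phosphonate); and, in each ring, C5–C6 together with C3–C4.
- Enabling feature: ring atoms C6–C1(Me2)–C2–C3 plus exocyclic C7 are a masked symmetrical 3,3-dimethylpentanedial (C7 and C3 are its two CHO carbons). C5(CH3)–C4(O) is a masked (E)-1-nitropropene, with NO2 standing in for the C4 oxygen. One amine-catalysed Michael (C5–C6) / Henry (C3–C4) domino therefore closes the whole cyclohexane.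
- Forward order: ring first (step 5); NO2 to C4 ketone (Nef); C7–C11 chain; C4 and C3 carbinols adjusted; C15 phosphonium salt; polyene assembly; regioselective sulfation.
- Stereochemistry: C5 from the prolinol silyl ether catalyst; C6 by thermodynamic relay from C5; C4 by hydroxyl-directed hydride delivery; C3 by oxidation and equatorial hydride attack anti to the axial C1 methyl; chain double bonds E by olefination and thermal equilibration.

Key step: step 5

Remark on numbering: carotenoid locants are used in the text (C1 = CMe2, C2 = CH2, C3 and C4 = oxygenated carbons, C5 = CH–CH3, C6 = ring carbon bearing the chain, C7–C15 = chain); compound names use systematic locants.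
Assumption: the target is drawn as the free bis(hydrogen sulfate), so the sulfate salt formed in the last step is protonated on a cation-exchange resin in the cold.

**Step 1**
Reactants: 1 3,3-dimethylglutaric anhydride
Product: 2 3,3-dimethylpentane-1,5-diol
Conditions: LiAlH4, THF, 0 °C → reflux; aq. NaOH work-up
Reagents that add atoms: none
Why: LiAlH4 reduction of a cyclic anhydride takes both acyl carbons to CH2OH and gives the symmetrical 1,5-diol; no stereocenter is formed.

**Step 2**
Reactants: 2 3,3-dimethylpentane-1,5-diol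
Product: 3 3,3-dimethylpentanedial
Conditions: (COCl)2, DMSO, CH2Cl2, −78 °C; Et3N, −78 → 0 °C; used crude
Reagents that add atoms: none
Why: Swern oxidation should stop at the aldehyde for both primary alcohols and avoids the hydrate and over-oxidation problems of aqueous oxidants; the dial is achiral.

**Step 3**
Reactants: 4 nitromethane; 5 acetaldehyde
Product: 6 1-nitropropan-2-ol (racemic)
Conditions: NaOH (cat.), MeOH–H2O, 0 °C → rt; AcOH quench
Reagents that add atoms: none
Why: Base-catalysed Henry (nitroaldol) reaction; the carbinol centre is formed racemic and is destroyed in step 4.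

**Step 4**
Reactants: 6 1-nitropropan-2-ol
Product: 8 (E)-1-nitroprop-1-ene, via 1-nitropropan-2-yl methanesulfonate 7 (not isolated)
Conditions: MsCl, Et3N, CH2Cl2, −10 → 0 °C; used as a solution
Reagents that add atoms: none
Why: Mesylation followed by E1cB elimination (nitroaldol dehydration) should give the conjugated nitroalkene as the thermodynamically favoured E isomer.

**Step 5**
Reactants: 3 3,3-dimethylpentanedial (excess); 8 (E)-1-nitroprop-1-ene
Product: 10 (1R,4S,5S,6R)-4-hydroxy-2,2,6-trimethyl-5-nitrocyclohexane-1-carbaldehyde, via Michael adduct 9 (not isolated)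
Conditions: (S)-α,α-diphenylprolinol trimethylsilyl ether (10 mol %), PhCO2H (10 mol %), THF, 0 °C → rt; then 1,8-diazabicyclo[5.4.0]undec-7-ene (20 mol %), rt
Reagents that add atoms: none
Why: The secondary amine condenses with one of the two equivalent aldehydes of 3 to an E-enamine whose α-carbon (future C6) adds to C5 of nitroalkene 8 on the face left open by the diphenyl(silyloxy)methyl group, which fixes C5 as R and gives the syn adduct 9 after hydrolysis. The nitronate carbon C4 then attacks the remote aldehyde C3 in an intramolecular Henry reaction, a 6-(enolexo)-exo-trig closure that is the only ring size open to it (attack on the C7 aldehyde would give a four-membered ring). The closest known reaction type is the diarylprolinol silyl ether-catalysed domino Michael/Henry reaction of pentane-1,5-dials with nitroalkenes; here the dial merely carries a 3,3-dimethyl group, which should favour cyclisation (gem-dialkyl effect). C6 is epimerisable α to the aldehyde and the Henry step is reversible, so under the amine and the amidine finish C6, C4 and C3 should settle in the all-equatorial chair dictated by the fixed C5 centre: CHO trans to CH3, NO2 and OH equatorial, the OH kept away from the axial C1 methyl. The step needs mono-addition (secured by the excess of 3 and by the ring closure that consumes the second aldehyde) and enantiofacial control (secured by the catalyst).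

**Step 6**
Reactants: 10 (1R,4S,5S,6R)-4-hydroxy-2,2,6-trimethyl-5-nitrocyclohexane-1-carbaldehyde
Product: 11 (1R,4S,5S,6R)-4-[(tert-butyldimethylsilyl)oxy]-2,2,6-trimethyl-5-nitrocyclohexane-1-carbaldehyde
Conditions: TBSOTf, 2,6-lutidine, CH2Cl2, −78 → 0 °C
Reagents that add atoms: tert-butyldimethylsilyl triflate, CC(C)(C)[Si](C)(C)OS(=O)(=O)C(F)(F)F
Why: Silylation of the equatorial secondary alcohol blocks retro-Henry cleavage and hydroxyl participation in the base-mediated steps that follow; no stereocenter is touched.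

**Step 7**
Reactants: 11 (1R,4S,5S,6R)-4-[(tert-butyldimethylsilyl)oxy]-2,2,6-trimethyl-5-nitrocyclohexane-1-carbaldehyde
Product: 13 (1R,4S,6R)-4-[(tert-butyldimethylsilyl)oxy]-2,2,6-trimethyl-5-oxocyclohexane-1-carbaldehyde, via sodium nitronate 12 (not isolated)
Conditions: NaOMe, MeOH, 0 °C; then aq. TiCl3, NH4OAc, rt
Reagents that add atoms: water, O
Why: Nef reaction in its reductive variant: trivalent titanium reduces the nitronate to the imine, which hydrolyses in the buffered medium to the C4 ketone; C3, C5 and C6 are not involved and already carry equatorial groups.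

**Step 8**
Reactants: 13 (1R,4S,6R)-4-[(tert-butyldimethylsilyl)oxy]-2,2,6-trimethyl-5-oxocyclohexane-1-carbaldehyde; 14 ethyl (2E)-4-(diethoxyphosphoryl)-3-methylbut-2-enoate
Product: 15 ethyl (2E,4E)-5-[(1R,4S,6R)-4-[(tert-butyldimethylsilyl)oxy]-2,2,6-trimethyl-5-oxocyclohexyl]-3-methylpenta-2,4-dienoate
Conditions: 14, LiN(SiMe3)2, THF, −78 °C; then 13, −78 → 0 °C
Reagents that add atoms: none
Why: Horner–Wadsworth–Emmons olefination with the lithiated C5 phosphonate is chemoselective for the aldehyde over the hindered ketone and should form C7=C8 with E geometry, delivering the C7–C11 chain at the ester level; C6 keeps its equatorial configuration.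

**Step 9**
Reactants: 15 ethyl (2E,4E)-5-[(1R,4S,6R)-4-[(tert-butyldimethylsilyl)oxy]-2,2,6-trimethyl-5-oxocyclohexyl]-3-methylpenta-2,4-dienoate
Product: 16 ethyl (2E,4E)-5-[(1R,4S,6R)-4-hydroxy-2,2,6-trimethyl-5-oxocyclohexyl]-3-methylpenta-2,4-dienoate
Conditions: HF·pyridine, THF–pyridine, 0 °C → rt
Reagents that add atoms: none
Why: Fluoride cleavage of the silyl ether under buffered, non-basic conditions (no α-ketol isomerisation) frees the C3 hydroxyl that is needed as a directing group in step 10.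

**Step 10**
Reactants: 16 ethyl (2E,4E)-5-[(1R,4S,6R)-4-hydroxy-2,2,6-trimethyl-5-oxocyclohexyl]-3-methylpenta-2,4-dienoate
Product: 17 ethyl (2E,4E)-5-[(1R,4S,5S,6R)-4,5-dihydroxy-2,2,6-trimethylcyclohexyl]-3-methylpenta-2,4-dienoate
Conditions: Me4NBH(OAc)3, AcOH–MeCN, −20 °C
Reagents that add atoms: none
Why: Hydroxyl-directed reduction (Saksena–Evans type): the acetoxyborohydride bound to the C3 oxygen delivers hydride intramolecularly to the axial face of the C4 ketone, which should make the new C4 hydroxyl equatorial, trans to the C3 hydroxyl and trans to the C5 methyl, while the dienoate is inert.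

**Step 11**
Reactants: 17 ethyl (2E,4E)-5-[(1R,4S,5S,6R)-4,5-dihydroxy-2,2,6-trimethylcyclohexyl]-3-methylpenta-2,4-dienoate
Product: 19 ethyl (2E,4E)-5-[(1R,4S,5S,6R)-5-acetoxy-4-[(tert-butyldimethylsilyl)oxy]-2,2,6-trimethylcyclohexyl]-3-methylpenta-2,4-dienoate, via C3 silyl ether 18 (not isolated)
Conditions: TBSCl, imidazole, DMF, 0 °C; then Ac2O, 4-(dimethylamino)pyridine (cat.), rt
Reagents that add atoms: tert-butyldimethylsilyl chloride, CC(C)(C)[Si](C)(C)Cl; acetic anhydride, CC(=O)OC(C)=O
Why: Silylation should select the less hindered equatorial C3 hydroxyl (the C4 hydroxyl is flanked by the C5 methyl), and acetylation of the remaining C4 hydroxyl in the same pot then differentiates the two oxygens; no stereocenter changes.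

**Step 12**
Reactants: 19 ethyl (2E,4E)-5-[(1R,4S,5S,6R)-5-acetoxy-4-[(tert-butyldimethylsilyl)oxy]-2,2,6-trimethylcyclohexyl]-3-methylpenta-2,4-dienoate
Product: 20 ethyl (2E,4E)-5-[(1R,5S,6R)-5-acetoxy-2,2,6-trimethyl-4-oxocyclohexyl]-3-methylpenta-2,4-dienoate
Conditions: CrO3, H2SO4, H2O, acetone, 0 °C → rt
Reagents that add atoms: none
Why: Jones oxidation: the aqueous acid cleaves the silyl ether and the liberated secondary alcohol is oxidised in situ to the C3 ketone (oxidative desilylation), and the acidic medium excludes base-induced acetyl migration; C4 is untouched.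

**Step 13**
Reactants: 20 ethyl (2E,4E)-5-[(1R,5S,6R)-5-acetoxy-2,2,6-trimethyl-4-oxocyclohexyl]-3-methylpenta-2,4-dienoate
Product: 21 ethyl (2E,4E)-5-[(1R,4R,5S,6R)-5-acetoxy-4-hydroxy-2,2,6-trimethylcyclohexyl]-3-methylpenta-2,4-dienoate
Conditions: LiBH(sBu)3, THF, −78 °C; aq. NH4Cl
Reagents that add atoms: none
Why: Ketone reduction with the bulky LiBH(sBu)3 by equatorial attack, anti to the axial C1 methyl that blocks the axial trajectory, should give the axial C3 alcohol (3R in carotenoid locants), cis to the C4 acetate, which is the net inversion of the Henry carbinol.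

**Step 14**
Reactants: 21 ethyl (2E,4E)-5-[(1R,4R,5S,6R)-5-acetoxy-4-hydroxy-2,2,6-trimethylcyclohexyl]-3-methylpenta-2,4-dienoate
Product: 22 (2E,4E)-5-[(1R,4R,5S,6R)-4,5-dihydroxy-2,2,6-trimethylcyclohexyl]-3-methylpenta-2,4-dien-1-ol
Conditions: iBu2AlH, CH2Cl2, −78 → 0 °C; aq. potassium sodium tartrate
Reagents that add atoms: none
Why: iBu2AlH reduces the dienoate 1,2 to the primary allylic alcohol and at the same time cleaves the acetate, giving the free cis-diol; no stereocenter is affected.

**Step 15**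
Reactants: 22 (2E,4E)-5-[(1R,4R,5S,6R)-4,5-dihydroxy-2,2,6-trimethylcyclohexyl]-3-methylpenta-2,4-dien-1-ol
Product: 23 [(2E,4E)-5-[(1R,4R,5S,6R)-4,5-dihydroxy-2,2,6-trimethylcyclohexyl]-3-methylpenta-2,4-dien-1-yl]triphenylphosphonium bromide
Conditions: PPh3·HBr, MeOH, rt
Reagents that add atoms: triphenylphosphine hydrobromide, [Br-].[PH+](c1ccccc1)(c1ccccc1)c1ccccc1
Why: Phosphonium salt formation from an allylic alcohol (ionisation to the pentadienyl cation and capture by PPh3 at the terminal carbon), the standard entry to C15 Wittig salts, which tolerates free secondary hydroxyls and should funnel C9=C10 to E.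

**Step 16**
Reactants: 23 the C15 phosphonium bromide (2 equiv); 24 (2E,4E,6E)-2,7-dimethylocta-2,4,6-trienedial
Product: 26 (all-E,3R,4S,5R,6R,3'R,4'S,5'R,6'R)-5,6,5',6'-tetrahydro-β,β-carotene-3,4,3',4'-tetrol, via C25 apo-aldehyde 25 (not isolated)
Conditions: NaOMe, MeOH–CH2Cl2, 0 °C → rt, dark, argon; then EtOH, reflux
Reagents that add atoms: none
Why: Twofold Wittig olefination of the C10 dialdehyde (C15 + C10 + C15 carotenoid assembly, free hydroxyls tolerated) forms C11=C12 and C11'=C12'; Z isomers at these disubstituted bonds should equilibrate thermally to the all-E polyene.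

**Step 17**
Reactants: 26 (all-E,3R,4S,5R,6R,3'R,4'S,5'R,6'R)-5,6,5',6'-tetrahydro-β,β-carotene-3,4,3',4'-tetrol
Product: 27 (all-E,3R,4S,5R,6R,3'R,4'S,5'R,6'R)-5,6,5',6'-tetrahydro-β,β-carotene-3,4,3',4'-tetrol 4,4'-bis(hydrogen sulfate)
Conditions: SO3·pyridine, pyridine–DMF, 0 °C, dark; then H+ cation-exchange resin, 0 °C
Reagents that add atoms: sulfur trioxide–pyridine complex, O=S(=O)([O-])[n+]1ccccc1
Why: O-Sulfonation should occur only at the equatorial C4 and C4' hydroxyls, because each C3 hydroxyl is axial and 1,3-diaxial to a C1 methyl (equatorial-selective sulfation of cis-1,2-diols); cation exchange then gives the hydrogen sulfate form.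

**Compound list**
1 | 3,3-dimethylglutaric anhydride (4,4-dimethyloxane-2,6-dione) | CC1(C)CC(=O)OC(=O)C1 | starting material
2 | 3,3-dimethylpentane-1,5-diol | OCCC(C)(C)CCO | intermediate
3 | 3,3-dimethylpentanedial | O=CCC(C)(C)CC=O | intermediate
4 | nitromethane | C[N+](=O)[O-] | starting material
5 | acetaldehyde | CC=O | starting material
6 | 1-nitropropan-2-ol (racemic) | CC(O)C[N+](=O)[O-] | intermediate
7 | 1-nitropropan-2-yl methanesulfonate (racemic, not isolated) | CC(OS(C)(=O)=O)C[N+](=O)[O-] | intermediate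
8 | (E)-1-nitroprop-1-ene | C/C=C/[N+](=O)[O-] | intermediate
9 | (2S)-3,3-dimethyl-2-[(2R)-1-nitropropan-2-yl]pentanedial (Michael adduct, not isolated) | O=C[C@@H]([C@@H](C)C[N+](=O)[O-])C(C)(C)CC=O | intermediate
10 | (1R,4S,5S,6R)-4-hydroxy-2,2,6-trimethyl-5-nitrocyclohexane-1-carbaldehyde | O=C[C@@H]1[C@@H](C)[C@H]([N+](=O)[O-])[C@@H](O)CC1(C)C | intermediate
11 | (1R,4S,5S,6R)-4-[(tert-butyldimethylsilyl)oxy]-2,2,6-trimethyl-5-nitrocyclohexane-1-carbaldehyde | O=C[C@@H]1[C@@H](C)[C@H]([N+](=O)[O-])[C@@H](O[Si](C)(C)C(C)(C)C)CC1(C)C | intermediate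
12 | sodium nitronate of 11 (C4 planar, not isolated) | [Na+].O=C[C@@H]1[C@@H](C)C(=[N+]([O-])[O-])[C@@H](O[Si](C)(C)C(C)(C)C)CC1(C)C | intermediate
13 | (1R,4S,6R)-4-[(tert-butyldimethylsilyl)oxy]-2,2,6-trimethyl-5-oxocyclohexane-1-carbaldehyde | O=C[C@@H]1[C@@H](C)C(=O)[C@@H](O[Si](C)(C)C(C)(C)C)CC1(C)C | intermediate
14 | ethyl (2E)-4-(diethoxyphosphoryl)-3-methylbut-2-enoate (triethyl 3-methyl-4-phosphonocrotonate) | CCOC(=O)/C=C(C)/CP(=O)(OCC)OCC | starting material
15 | ethyl (2E,4E)-5-[(1R,4S,6R)-4-[(tert-butyldimethylsilyl)oxy]-2,2,6-trimethyl-5-oxocyclohexyl]-3-methylpenta-2,4-dienoate | CCOC(=O)/C=C(C)/C=C/[C@@H]1[C@@H](C)C(=O)[C@@H](O[Si](C)(C)C(C)(C)C)CC1(C)C | intermediate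
16 | ethyl (2E,4E)-5-[(1R,4S,6R)-4-hydroxy-2,2,6-trimethyl-5-oxocyclohexyl]-3-methylpenta-2,4-dienoate | CCOC(=O)/C=C(C)/C=C/[C@@H]1[C@@H](C)C(=O)[C@@H](O)CC1(C)C | intermediate
17 | ethyl (2E,4E)-5-[(1R,4S,5S,6R)-4,5-dihydroxy-2,2,6-trimethylcyclohexyl]-3-methylpenta-2,4-dienoate | CCOC(=O)/C=C(C)/C=C/[C@@H]1[C@@H](C)[C@H](O)[C@@H](O)CC1(C)C | intermediate
18 | ethyl (2E,4E)-5-[(1R,4S,5S,6R)-4-[(tert-butyldimethylsilyl)oxy]-5-hydroxy-2,2,6-trimethylcyclohexyl]-3-methylpenta-2,4-dienoate (not isolated) | CCOC(=O)/C=C(C)/C=C/[C@@H]1[C@@H](C)[C@H](O)[C@@H](O[Si](C)(C)C(C)(C)C)CC1(C)C | intermediate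
19 | ethyl (2E,4E)-5-[(1R,4S,5S,6R)-5-acetoxy-4-[(tert-butyldimethylsilyl)oxy]-2,2,6-trimethylcyclohexyl]-3-methylpenta-2,4-dienoate | CCOC(=O)/C=C(C)/C=C/[C@@H]1[C@@H](C)[C@H](OC(C)=O)[C@@H](O[Si](C)(C)C(C)(C)C)CC1(C)C | intermediate
20 | ethyl (2E,4E)-5-[(1R,5S,6R)-5-acetoxy-2,2,6-trimethyl-4-oxocyclohexyl]-3-methylpenta-2,4-dienoate | CCOC(=O)/C=C(C)/C=C/[C@@H]1[C@@H](C)[C@H](OC(C)=O)C(=O)CC1(C)C | intermediate
21 | ethyl (2E,4E)-5-[(1R,4R,5S,6R)-5-acetoxy-4-hydroxy-2,2,6-trimethylcyclohexyl]-3-methylpenta-2,4-dienoate | CCOC(=O)/C=C(C)/C=C/[C@@H]1[C@@H](C)[C@H](OC(C)=O)[C@H](O)CC1(C)C | intermediate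
22 | (2E,4E)-5-[(1R,4R,5S,6R)-4,5-dihydroxy-2,2,6-trimethylcyclohexyl]-3-methylpenta-2,4-dien-1-ol | OC/C=C(C)/C=C/[C@@H]1[C@@H](C)[C@H](O)[C@H](O)CC1(C)C | intermediate
23 | [(2E,4E)-5-[(1R,4R,5S,6R)-4,5-dihydroxy-2,2,6-trimethylcyclohexyl]-3-methylpenta-2,4-dien-1-yl]triphenylphosphonium bromide | [Br-].c1ccc(cc1)[P+](c1ccccc1)(c1ccccc1)C/C=C(C)/C=C/[C@@H]1[C@@H](C)[C@H](O)[C@H](O)CC1(C)C | intermediate
24 | (2E,4E,6E)-2,7-dimethylocta-2,4,6-trienedial | O=C/C(C)=C/C=C/C=C(C)/C=O | starting material
25 | (2E,4E,6E,8E,10E,12E)-13-[(1R,4R,5S,6R)-4,5-dihydroxy-2,2,6-trimethylcyclohexyl]-2,7,11-trimethyltrideca-2,4,6,8,10,12-hexaenal (not isolated) | O=C/C(C)=C/C=C/C=C(C)/C=C/C=C(C)/C=C/[C@@H]1[C@@H](C)[C@H](O)[C@H](O)CC1(C)C | intermediate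
26 | (all-E,3R,4S,5R,6R,3'R,4'S,5'R,6'R)-5,6,5',6'-tetrahydro-β,β-carotene-3,4,3',4'-tetrol | CC(/C=C/C=C(C)/C=C/[C@@H]1[C@@H](C)[C@H](O)[C@H](O)CC1(C)C)=C\C=C\C=C(C)\C=C\C=C(C)\C=C\[C@@H]1[C@@H](C)[C@H](O)[C@H](O)CC1(C)C | intermediate
27 | (all-E,3R,4S,5R,6R,3'R,4'S,5'R,6'R)-5,6,5',6'-tetrahydro-β,β-carotene-3,4,3',4'-tetrol 4,4'-bis(hydrogen sulfate) | CC(/C=C/C=C(C)/C=C/[C@@H]1[C@@H](C)[C@H](OS(=O)(=O)O)[C@H](O)CC1(C)C)=C\C=C\C=C(C)\C=C\C=C(C)\C=C\[C@@H]1[C@@H](C)[C@H](OS(=O)(=O)O)[C@H](O)CC1(C)C | target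

**Step count**
Total: 17 steps. Longest linear sequence: 15 steps (steps 1, 2 and 5–17, from 1 to 27).

**Steps most likely to fail**

Step 5. The Michael addition may be outrun by self-aldol oligomerisation of the unprotected dialdehyde, and ring closure with C6 epimerisation may stop at a mixture of open and cyclised diastereomers. The fallback separates the two events and masks one aldehyde. It sets out from 3: sub-stoichiometric mono-acetalisation (HC(OMe)3, MeOH, p-toluenesulfonic acid cat.; separation from 3 and the bis-acetal) gives 5,5-dimethoxy-3,3-dimethylpentanal F1. The same prolinol silyl ether catalyst then performs only the Michael addition to 8 and should give (2S)-5,5-dimethoxy-3,3-dimethyl-2-[(2R)-1-nitropropan-2-yl]pentanal F2, which can be purified. Aqueous trifluoroacetic acid unmasks the second aldehyde (compound 9), and a separate amidine-mediated Henry closure and equilibration returns to the route at 10.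

Step 7. The silyloxy group may be lost by β-elimination from the nitronate, and the free aldehyde may be consumed in aldol-type reactions under methoxide. The fallback avoids the nitronate. It sets out from 11: reduction of the nitro group with SnCl2, PhSH and Et3N in MeCN should give (1R,4S,6R)-4-[(tert-butyldimethylsilyl)oxy]-5-(hydroxyimino)-2,2,6-trimethylcyclohexane-1-carbaldehyde F3. Cleavage of the oxime with aqueous TiCl3 buffered by NH4OAc returns to the route at 13.

Step 17. Discrimination between the equatorial C4 and the axial C3 hydroxyls may be insufficient, leading to mis-sulfation or over-sulfation of the tetrol. The fallback uses a temporary tin acetal as regiodirecting group. It sets out from 26: brief heating with Bu2SnO in MeOH–toluene gives the 3,4:3',4'-bis-O-(dibutylstannylene) acetal F4, in which the equatorial C4 oxygen is the activated one. SO3·NMe3 in DMF at room temperature then sulfates that position only, and aqueous work-up with cation exchange returns to the route at 27.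

**Further compounds**
F1 | step 5 | 5,5-dimethoxy-3,3-dimethylpentanal | COC(OC)CC(C)(C)CC=O
F2 | step 5 | (2S)-5,5-dimethoxy-3,3-dimethyl-2-[(2R)-1-nitropropan-2-yl]pentanal | O=C[C@@H]([C@@H](C)C[N+](=O)[O-])C(C)(C)CC(OC)OC
F3 | step 7 | (1R,4S,6R)-4-[(tert-butyldimethylsilyl)oxy]-5-(hydroxyimino)-2,2,6-trimethylcyclohexane-1-carbaldehyde | O=C[C@@H]1[C@@H](C)C(=NO)[C@@H](O[Si](C)(C)C(C)(C)C)CC1(C)C
F4 | step 17 | 3,4:3',4'-bis-O-(dibutylstannylene) acetal of 26 | CC(/C=C/C=C(C)/C=C/[C@@H]1[C@@H](C)[C@@H]2O[Sn](CCCC)(CCCC)O[C@@H]2CC1(C)C)=C\C=C\C=C(C)\C=C\C=C(C)\C=C\[C@@H]1[C@@H](C)[C@@H]2O[Sn](CCCC)(CCCC)O[C@@H]2CC1(C)C
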